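**Retrosynthetic overview**

1. The target is the diacetate of a triol that arises by anti hydrolytic opening, at the allylic carbon C2, of a C1–C2 vinyl epoxide.
2. The trans C5/C6 dibenzoate comes from an all-cis epoxy cis-diol by Mitsunobu inversion at allylic C5 (benzoic acid) followed by benzoylation at C6.
3. The C3=C4 double bond and the free C6–OH come from a 7-oxanorbornanone ketol by Kishner–Leonard eliminative opening of the C3–O–C6 bridge (the C4 ketone carbon becomes =CH).
4. The ketol comes from a 7-oxanorbornadiene by exo epoxidation of C1=C2, exo dihydroxylation of the vinyl sulfone C4=C5 (sulfinate lost) and lipase resolution.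
5. The 7-oxanorbornadiene comes from a 3-(silyloxymethyl)furan and ethynyl p-tolyl sulfone by [4+2] cycloaddition, the only ring-forming event (carbocycle C1–C6; the oxygen bridge is temporary). Enabling feature: C6–O and the sp2 carbon C3 stand 1,4 across the six-membered ring, so the ring is an opened 7-oxanorbornene, i.e. a furan (C3, C2, C1, C6 and O) plus the two-carbon unit C4–C5.

Key step: step 2

Remark: all intermediates carry the ring locants of the target (C1 quaternary carbon bearing CH2O, C2 the CH–OAc carbon, C3=C4, C5 and C6 the CH–OBz carbons); O7 is the former furan oxygen bridging C3 and C6, and exo means the face of O7.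
Remark: the Diels–Alder adduct and the two isolated compounds after it are racemates (as is the transient diol between them); their SMILES show the enantiomer that is carried on.
Remark: it is assumed that screening provides a lipase that acylates the unwanted enantiomer of the racemic ketol faster, so that the wanted enantiomer is recovered as the free alcohol.

**Step 1**
Reactants: 1 furan-3-ylmethanol
Product: 2 tert-butyl(furan-3-ylmethoxy)dimethylsilane
Conditions: TBSCl, imidazole, DMF, 0 °C to rt
Reagents that add atoms: tert-butyldimethylsilyl chloride (TBSCl), CC(C)(C)[Si](C)(C)Cl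
Why: Imidazole-promoted silyl ether formation on a primary alcohol is reliable, creates no stereocenter, and gives an ether stable to the oxidants and bases ahead whose bulk also supports the regiocontrol of step 2.

**Step 2**
Reactants: 2 tert-butyl(furan-3-ylmethoxy)dimethylsilane; 3 ethynyl p-tolyl sulfone
Product: 4 rac-(3S,6S)-1-{[tert-butyl(dimethyl)silyl]oxymethyl}-4-(4-methylbenzenesulfonyl)-3,6-epoxycyclohexa-1,4-diene (a 2,5-disubstituted 7-oxabicyclo[2.2.1]hepta-2,5-diene)
Conditions: toluene, 50 °C, sealed vessel, slight excess of 2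
Reagents that add atoms: none
Why: Normal-electron-demand Diels–Alder cycloaddition, concerted but asynchronous: the furan HOMO (largest coefficient at the α-carbon next to the 3-substituent, the future C6) meets the alkynyl sulfone LUMO (largest coefficient at the unsubstituted β-carbon, the future C5), so C5–C6 forms ahead of C3–C4 and the sulfonyl carbon C4 ends on the α-carbon remote from CH2OTBS. The closest known reaction type is the [4+2] cycloaddition of furans with ethynyl aryl sulfones to 2-sulfonyl-7-oxanorbornadienes. The six-membered carbocycle C1–C6 is closed by intermolecular [4+2] cycloaddition, both σ-bonds being made suprafacially on one furan face, with the furan oxygen left as a temporary C3–O–C6 bridge. The new stereocenters C3 and C6 are the bridgeheads, their cis relation is fixed by the bicyclic geometry, the adduct is racemic (enantiomer selected in step 5), and the C6–O bond later controls every other stereocenter through the exo face. The step needs regioselectivity (sulfonyl on C4, not C5), which the electronic bias and the steric clash between the arylsulfonyl and CH2OTBS groups should both favour, and mono-addition, which follows because the product vinyl sulfone is a much weaker dienophile than the alkyne; any regioisomer is removed by chromatography.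

**Step 3**
Reactants: 4 rac-7-oxanorbornadiene vinyl sulfone
Product: 5 rac-(1S,2R,3S,6S)-1-{[tert-butyl(dimethyl)silyl]oxymethyl}-4-(4-methylbenzenesulfonyl)-1,2:3,6-diepoxycyclohex-4-ene (1,2-epoxide exo)
Conditions: mCPBA, NaHCO3, CH2Cl2, 0 °C to rt
Reagents that add atoms: 3-chloroperoxybenzoic acid (mCPBA), OOC(=O)c1cccc(Cl)c1
Why: Prilezhaev epoxidation is chemoselective for the electron-rich trisubstituted C1=C2 bond (the vinyl sulfone is inert to peracid) and occurs on the exo face, which sets C1 and C2 with the epoxide oxygen syn to O7 and CH2OTBS endo.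

**Step 4**
Reactants: 5 rac-epoxy vinyl sulfone
Product: 7 rac-(1R,2R,3S,5R,6S)-5-hydroxy-1-{[tert-butyl(dimethyl)silyl]oxymethyl}-1,2:3,6-diepoxycyclohexan-4-one (5-OH exo), via hydroxy sulfone diol 6 (not isolated)
Conditions: OsO4 (cat.), NMO, acetone/H2O, rt
Reagents that add atoms: osmium tetroxide (oxygen carrier), O=[Os](=O)(=O)=O; N-methylmorpholine N-oxide (NMO), C[N+]1([O-])CCOCC1; water, O
Why: Upjohn dihydroxylation of the strained vinyl sulfone occurs on the exo face and the α-hydroxy sulfone collapses with loss of sulfinate, so the alkynyl sulfone has served as a hydroxyketene equivalent: C4 becomes a ketone and C5 gains an exo hydroxyl (new stereocenter, cis to O7).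

**Step 5**
Reactants: 7 rac-ketol
Product: 8 (1R,2R,3S,5R,6S)-5-hydroxy-1-{[tert-butyl(dimethyl)silyl]oxymethyl}-1,2:3,6-diepoxycyclohexan-4-one, single enantiomer
Conditions: Burkholderia cepacia lipase (immobilized), vinyl acetate, MTBE, 30 °C, stopped a little beyond half conversion
Reagents that add atoms: none
Why: Lipase-catalysed kinetic resolution by enantioselective transesterification of a secondary alcohol, a reaction type established for exo alcohols on rigid oxabicyclic frameworks, should leave the wanted enantiomer unacylated and so fixes the absolute configuration of C1, C2, C5 and C6 at once; no new stereocenter is formed.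

**Step 6**
Reactants: 8 ketol
Product: 11 (1S,2R,5S,6S)-1-{[tert-butyl(dimethyl)silyl]oxymethyl}-1,2-epoxycyclohex-3-ene-5,6-diol (epoxide oxygen and both hydroxyls on one face), via hydrazone 9 (not isolated), via alkenyldiazene 10 (not isolated)
Conditions: N2H4·H2O, AcOH (cat.), EtOH, rt; evaporate; KOt-Bu (0.3 equiv), DMSO, rt
Reagents that add atoms: none
Why: Kishner–Leonard eliminative reduction (the course of the Wharton transposition): the hydrazone anion, carbanionic at C4, expels the α-alkoxide O7 from C3 with relief of bicyclic strain (the deprotonated C5–OH cannot leave), and the alkenyldiazene loses N2 and is protonated at C4, so the ketone carbon becomes the CH of C3=C4 while the bridge oxygen stays on C6 with its configuration untouched; no stereocenter is created.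

**Step 7**
Reactants: 11 cis-diol
Product: 12 (1S,2R,5R,6S)-1-{[tert-butyl(dimethyl)silyl]oxymethyl}-6-hydroxy-1,2-epoxycyclohex-3-en-5-yl benzoate (5-OBz trans to 6-OH)
Conditions: PhCO2H, PPh3, DIAD, THF, 0 °C to rt
Reagents that add atoms: benzoic acid, OC(=O)c1ccccc1
Why: Mitsunobu reaction with inversion: only the allylic C5–OH should be displaced, because SN2 attack at C6 is blocked by the adjacent fully substituted C1, so benzoate enters C5 from the face opposite the C6 oxygen and sets the 5,6-trans relationship.

**Step 8**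
Reactants: 12 hydroxy benzoate
Product: 13 (1R,2R,5R,6S)-1-{[tert-butyl(dimethyl)silyl]oxymethyl}-1,2-epoxycyclohex-3-ene-5,6-diyl dibenzoate
Conditions: BzCl, pyridine, DMAP (cat.), CH2Cl2, 0 °C to rt
Reagents that add atoms: benzoyl chloride, O=C(Cl)c1ccccc1
Why: DMAP-catalysed O-acylation of the remaining secondary alcohol proceeds with retention at C6 and creates no stereocenter.

**Step 9**
Reactants: 13 epoxy dibenzoate
Product: 14 (1R,2S,5R,6S)-1,2-dihydroxy-1-(hydroxymethyl)cyclohex-3-ene-5,6-diyl dibenzoate
Conditions: HClO4 (cat.), THF/H2O, rt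
Reagents that add atoms: water, O
Why: Acid-catalysed hydrolysis of a vinyl epoxide: water attacks the allylic secondary C2 anti to the epoxide oxygen (borderline SN2, inversion), setting C2–OH trans to the C1–OH that stays on the face of the C6 oxygen, while the same acid cleaves the primary silyl ether.

**Step 10**
Reactants: 14 triol
Product: 15 [(1R,2S,5R,6S)-2-acetoxy-5,6-bis(benzoyloxy)-1-hydroxycyclohex-3-en-1-yl]methyl acetate (CNP0196993.1)
Conditions: Ac2O, pyridine, CH2Cl2, 0 °C to rt
Reagents that add atoms: acetic anhydride, CC(=O)OC(C)=O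
Why: Acetylation with Ac2O/pyridine esterifies the primary and the secondary hydroxyl but not the hindered tertiary C1–OH, giving the target without touching any stereocenter.

**Compound list**

1 | furan-3-ylmethanol | OCc1ccoc1 | starting material
2 | tert-butyl(furan-3-ylmethoxy)dimethylsilane | CC(C)(C)[Si](C)(C)OCc1ccoc1 | intermediate
3 | ethynyl p-tolyl sulfone (1-(ethynylsulfonyl)-4-methylbenzene) | C#CS(=O)(=O)c1ccc(C)cc1 | starting material
4 | rac-(3S,6S)-1-{[tert-butyl(dimethyl)silyl]oxymethyl}-4-(4-methylbenzenesulfonyl)-3,6-epoxycyclohexa-1,4-diene | [C@@H]12O[C@@H](C=C1CO[Si](C)(C)C(C)(C)C)C(S(=O)(=O)c1ccc(C)cc1)=C2 | intermediate (racemate)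
5 | rac-(1S,2R,3S,6S)-1-{[tert-butyl(dimethyl)silyl]oxymethyl}-4-(4-methylbenzenesulfonyl)-1,2:3,6-diepoxycyclohex-4-ene, 1,2-epoxide exo | [C@@H]12O[C@@H]([C@H]3O[C@@]13CO[Si](C)(C)C(C)(C)C)C(S(=O)(=O)c1ccc(C)cc1)=C2 | intermediate (racemate)
6 | rac-4-exo,5-exo-dihydroxy-4-endo-(4-methylbenzenesulfonyl) derivative of 5 (α-hydroxy sulfone diol) | [C@@H]12O[C@@H]([C@H]3O[C@@]13CO[Si](C)(C)C(C)(C)C)[C@@](O)(S(=O)(=O)c1ccc(C)cc1)[C@@H]2O | intermediate (not isolated, racemate)
7 | rac-(1R,2R,3S,5R,6S)-5-hydroxy-1-{[tert-butyl(dimethyl)silyl]oxymethyl}-1,2:3,6-diepoxycyclohexan-4-one, 5-OH exo | [C@@H]12O[C@@H]([C@H]3O[C@@]13CO[Si](C)(C)C(C)(C)C)C(=O)[C@@H]2O | intermediate (racemate)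
8 | (1R,2R,3S,5R,6S)-5-hydroxy-1-{[tert-butyl(dimethyl)silyl]oxymethyl}-1,2:3,6-diepoxycyclohexan-4-one, single enantiomer | [C@@H]12O[C@@H]([C@H]3O[C@@]13CO[Si](C)(C)C(C)(C)C)C(=O)[C@@H]2O | intermediate
9 | hydrazone of 8 at C4, (1R,2R,3R,5S,6S) | [C@@H]12O[C@@H]([C@H]3O[C@@]13CO[Si](C)(C)C(C)(C)C)C(=NN)[C@@H]2O | intermediate (not isolated)
10 | (1S,2R,5S,6S)-4-diazenyl-1-{[tert-butyl(dimethyl)silyl]oxymethyl}-1,2-epoxycyclohex-3-ene-5,6-diol | O[C@H]1[C@@H](O)C(N=N)=C[C@H]2O[C@@]12CO[Si](C)(C)C(C)(C)C | intermediate (not isolated)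
11 | (1S,2R,5S,6S)-1-{[tert-butyl(dimethyl)silyl]oxymethyl}-1,2-epoxycyclohex-3-ene-5,6-diol, all three oxygens on one face | O[C@H]1[C@@H](O)C=C[C@H]2O[C@@]12CO[Si](C)(C)C(C)(C)C | intermediate
12 | (1S,2R,5R,6S)-1-{[tert-butyl(dimethyl)silyl]oxymethyl}-6-hydroxy-1,2-epoxycyclohex-3-en-5-yl benzoate | O[C@H]1[C@H](OC(=O)c3ccccc3)C=C[C@H]2O[C@@]12CO[Si](C)(C)C(C)(C)C | intermediate
13 | (1R,2R,5R,6S)-1-{[tert-butyl(dimethyl)silyl]oxymethyl}-1,2-epoxycyclohex-3-ene-5,6-diyl dibenzoate | O=C(O[C@H]1[C@H](OC(=O)c3ccccc3)C=C[C@H]2O[C@@]12CO[Si](C)(C)C(C)(C)C)c1ccccc1 | intermediate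
14 | (1R,2S,5R,6S)-1,2-dihydroxy-1-(hydroxymethyl)cyclohex-3-ene-5,6-diyl dibenzoate | OC[C@@]1(O)[C@@H](O)C=C[C@@H](OC(=O)c2ccccc2)[C@@H]1OC(=O)c1ccccc1 | intermediate
15 | [(1R,2S,5R,6S)-2-acetoxy-5,6-bis(benzoyloxy)-1-hydroxycyclohex-3-en-1-yl]methyl acetate | CC(=O)OC[C@@]1(O)[C@@H](OC(C)=O)C=C[C@@H](OC(=O)c2ccccc2)[C@@H]1OC(=O)c1ccccc1 | target

**Totals and risks**

Total step count: 10. Longest linear sequence: 10 steps (1 to 15; 3 is used as bought).

Steps most likely to fail:

- **Step 6.** The hydrazone anion may be protonated at C4 before it expels the bridge oxygen (plain Wolff–Kishner reduction to CH2), or hydrazine may open the epoxide once the alkene has formed. The fallback is a Bernet–Vasella-type zinc fragmentation setting out from 8. Et3SiCl and imidazole give the 5-O-triethylsilyl ketone F1. NaBH4 (MeOH, 0 °C) reduces the C4 ketone from the exo face to the endo alcohol F2. Tf2O/pyridine followed by Bu4NI (toluene, 60 °C) gives the exo iodide F3. Zn dust (EtOH/THF, NH4Cl, reflux) inserts into the C4–I bond and the organozinc expels the bridge oxygen from C3, giving the ring-opened cyclohexenol F4 with C3=C4 and free C6–OH. PPTS in MeOH then removes the triethylsilyl group selectively and the route is rejoined at 11.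

- **Step 7.** Benzoate may attack C3 in SN2' fashion with allylic shift, the wrong hydroxyl may be activated, or elimination may compete. The fallback is an oxidation–reduction inversion setting out from 11. MnO2 (CH2Cl2) oxidizes only the allylic C5 alcohol to the 6-hydroxy enone F5. Hydroxyl-directed 1,2-reduction with Me4NBH(OAc)3 (AcOH/MeCN, −20 °C) delivers hydride from the face of C6–OH and gives the trans-5,6-diol F6. Excess BzCl with pyridine and DMAP benzoylates both hydroxyls and the route is rejoined at 13.

- **Step 9.** Regiocontrol of the epoxide opening may be lost (conjugate attack of water at C4 with shift of the double bond, or ionization without clean inversion), and acyl groups may migrate in acid. The fallback sets out from 13. HF·pyridine (THF, 0 °C) cleaves the silyl ether to the epoxy alcohol F7. Ti(OiPr)4-mediated opening with acetic acid, which for 2,3-epoxy alcohols takes place at the carbon remote from the carbinol (here allylic C2) with inversion, gives the C2 acetate F8. Ac2O/pyridine acetylates the primary hydroxyl and the route is rejoined at the target 15.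

Further compounds
F1 | step 6 | 5-O-triethylsilyl ether of ketol 8 | [C@@H]12O[C@@H]([C@H]3O[C@@]13CO[Si](C)(C)C(C)(C)C)C(=O)[C@@H]2O[Si](CC)(CC)CC
F2 | step 6 | C4 endo alcohol from reduction of F1 | [C@@H]12O[C@@H]([C@H]3O[C@@]13CO[Si](C)(C)C(C)(C)C)[C@@H](O)[C@@H]2O[Si](CC)(CC)CC
F3 | step 6 | C4 exo iodide | [C@@H]12O[C@@H]([C@H]3O[C@@]13CO[Si](C)(C)C(C)(C)C)[C@H](I)[C@@H]2O[Si](CC)(CC)CC
F4 | step 6 | 5-O-triethylsilyl ether of diol 11 | O[C@H]1[C@@H](O[Si](CC)(CC)CC)C=C[C@H]2O[C@@]12CO[Si](C)(C)C(C)(C)C
F5 | step 7 | (1S,2R,6R)-1-{[tert-butyl(dimethyl)silyl]oxymethyl}-6-hydroxy-1,2-epoxycyclohex-3-en-5-one | O[C@H]1C(=O)C=C[C@H]2O[C@@]12CO[Si](C)(C)C(C)(C)C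
F6 | step 7 | (1S,2R,5R,6S)-1-{[tert-butyl(dimethyl)silyl]oxymethyl}-1,2-epoxycyclohex-3-ene-5,6-diol, 5,6-trans | O[C@H]1[C@H](O)C=C[C@H]2O[C@@]12CO[Si](C)(C)C(C)(C)C
F7 | step 9 | (1R,2R,5R,6S)-1-(hydroxymethyl)-1,2-epoxycyclohex-3-ene-5,6-diyl dibenzoate | O=C(O[C@H]1[C@H](OC(=O)c3ccccc3)C=C[C@H]2O[C@@]12CO)c1ccccc1
F8 | step 9 | (1R,2S,5R,6S)-2-acetoxy-1-hydroxy-1-(hydroxymethyl)cyclohex-3-ene-5,6-diyl dibenzoate | OC[C@@]1(O)[C@@H](OC(C)=O)C=C[C@@H](OC(=O)c2ccccc2)[C@@H]1OC(=O)c1ccccc1
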